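Slowness is my first worry: the ratio asked for at the late time is an end value only if the slower of the two products has finished by then.

| flask | substrate | coupling partner | capture agent | free catalyst | second catalyst | remark | time |
|---|---|---|---|---|---|---|---|
| cedar | 1.1 M | 0.77 M | 0.022 M | 11 mM | 110 mM | the very flask that is asked about, followed so far |  |
| flask | 1.1 M | 0.770 M | 0.0220 M | 11 mM | 110 mM |  | 30 h |

cedar run (percent of the substrate charged)

| time / h | target / % | trapped intermediate / % |
|---|---|---|
| 0.500 | 58.2 | 1.1 |
| 1.50 | 69.9 | 1.5 |
| 3.00 | 69.3 | 2.4 |
| 4.00 | 70.0 | 2.6 |
| 6.00 | 70.4 | 1.6 |

(each reading ± 0.5 percentage points)

1. ratio of target to trapped intermediate at 6.0 min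
2. ratio of target to trapped intermediate at 30 h



I count turnovers. The coupling partner charged is 70.0% of the substrate, and target in the cedar run levels off at that height, reading 70.4% at 6.00 h, so I take one target per coupling partner. The capture agent charged is 2.00% of the substrate, and the last 3 readings of trapped intermediate average 2.20%, so I take one trapped intermediate per capture agent. The substrate covers both charges, which makes these two the limiting reagents of their two products. So I carry R = 35.0, the end ratio: the charge of coupling partner over the charge of capture agent.

Is the flask there by 30 h? At 0.500 h the cedar run reads target at 83.1% of its ceiling and trapped intermediate at 55.0% of its own, so trapping reads the slower, yet its reading at 3.00 h lies within the scatter of that ceiling. I commit to R = 35.0 at 30 h.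

The weak link is the last reading, whose ratio is 44.0 and could mean that the trapped intermediate decays. But it lies 0.4 percentage points below the ceiling, less than the scatter of 0.5 points, so I keep R. The count says nothing about 6.0 min, which comes before the first reading; that reading gives a ratio of 52.9.

The forecast gives 85 at 6.0 min, its own extrapolation, and 35 at 30 h, “assuming the trapped species stays stable”.

The flask gives 72.9 at 6.0 min, less than the forecast, and 35.0 at 30 h, level with R.

    substrate + free catalyst → free catalyst + open intermediate (k = 0.140 /M/s)
    coupling partner + second catalyst + open intermediate → second catalyst + target (k = 0.0260 /M²/s)
    open intermediate + capture agent → trapped intermediate (k = 0.00130 /M/s)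

A neighbour flask charged with 0.19 M of coupling partner, its other charges as in the recipe, has R = 8.64, the carried ratio scaled by that charge, and its result at 30 h is 8.64. Its target stands at 17.3% and its trapped intermediate at 2.00%, with coupling partner at 0% and capture agent at 0% of their charges. The open intermediate in that neighbour flask holds 80.7% of the substrate charged.

All runs are calculated for substances that don't exist, and the scatter is random.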